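**Retrosynthetic overview**
1. The oxepane is closed last by forming the C3–O16 bond: a hydrogen-atom-transfer hydroalkoxylation of the exocyclic C3=C18 alkene of tricycle 24, which also sets C3.
2. The oxonene (C6=C7) of 24 comes from ring-closing metathesis of diene 23; the C11 butanoate comes from reduction and acylation of the C11 ketone.
3. The tetrahydrofuran comes from hydroxy acetal 17 by O–C9 ring closure and convex-face methallylation; 17 comes from aldehyde 12 and alkenyl bromide 15.
4. The cyclohexane comes from an endo Diels–Alder reaction of enal 4 (Roche ester) with dienyl acetal 8, then hydroboration for C11/C12.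
5. Ring order: cyclohexane, then tetrahydrofuran, then oxonene, then oxepane.

Assumption: locants C1–C20 are those of the asbestinin skeleton (C1/C10 ring fusion, C2/C9 ether carbons, C3 quaternary, C11 acyloxy, C12 methyl-bearing, C14–C15–C16 side chain, C18 = C3 methyl); "upper face" means the face of the cyclohexane that carries C2 and C9.

**Step 1**
Reactants: 1 methyl (S)-3-hydroxy-2-methylpropanoate
Product: 2 methyl (S)-3-[(tert-butyldimethylsilyl)oxy]-2-methylpropanoate
Conditions: TBSCl, imidazole, CH2Cl2, 0 °C → rt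
Reagents that add atoms: tert-butyldimethylsilyl chloride, CC(C)(C)[Si](C)(C)Cl
Why: Standard silylation of the primary alcohol; the stereocentre (later C15) is not touched.

**Step 2**
Reactants: 2 methyl (S)-3-[(tert-butyldimethylsilyl)oxy]-2-methylpropanoate
Product: 3 (S)-3-[(tert-butyldimethylsilyl)oxy]-2-methylpropanal
Conditions: iBu2AlH (1.05 equiv), CH2Cl2, −78 °C; Rochelle salt work-up; used crude
Reagents that add atoms: none
Why: Partial ester reduction with DIBAL-H stops at the aldehyde because the tetrahedral aluminium hemiacetal survives at −78 °C; the α-stereocentre is kept by using the aldehyde cold and at once.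

**Step 3**
Reactants: 3 (S)-3-[(tert-butyldimethylsilyl)oxy]-2-methylpropanal
Product: 4 (R,E)-5-[(tert-butyldimethylsilyl)oxy]-4-methylpent-2-enal
Conditions: Ph3P=CHCHO, toluene, 80 °C
Reagents that add atoms: (triphenylphosphoranylidene)acetaldehyde, O=CC=P(c1ccccc1)(c1ccccc1)c1ccccc1
Why: Wittig olefination with a stabilised ylide gives the (E)-enal under base-free conditions, so the stereocentre is kept (the descriptor changes to R only through CIP priorities).

**Step 4**
Reactants: 5 methacrolein; 6 (1,3-dioxolan-2-ylmethyl)triphenylphosphonium bromide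
Product: 8 (E)-2-(3-methylbuta-1,3-dien-1-yl)-1,3-dioxolane, via phosphorus ylide 7 (not isolated)
Conditions: 6, KOtBu, THF, 0 °C; then 5, 0 °C → rt; then I2 (2 mol %), hexane, hν, rt
Reagents that add atoms: none
Why: Wittig olefination with a semi-stabilised ylide gives an E/Z mixture that iodine-catalysed isomerisation funnels to the (E)-diene needed for the cycloaddition.

**Step 5**
Reactants: 4 (R,E)-5-[(tert-butyldimethylsilyl)oxy]-4-methylpent-2-enal; 8 (E)-2-(3-methylbuta-1,3-dien-1-yl)-1,3-dioxolane
Product: 9 (1S,2R,6S)-6-[(R)-1-(tert-butyldimethylsilyloxy)propan-2-yl]-2-(1,3-dioxolan-2-yl)-4-methylcyclohex-3-ene-1-carbaldehyde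
Conditions: (5R)-5-benzyl-2,2,3-trimethylimidazolidin-4-one·TFA (20 mol %), MeCN/H2O 95:5, −10 °C, 72 h
Reagents that add atoms: none
Why: Iminium-catalysed (MacMillan) endo Diels–Alder reaction in which the 1-substituent and the 3-methyl group of the diene both direct C10 to the formyl-bearing C1; the (E)-enal fixes C2/C15 trans, the endo transition state fixes C9/C2 cis, and the catalyst benzyl group shields the C14 Re face so that C1 (S), C10 and C14 (S) are set.

**Step 6**
Reactants: 9 Diels–Alder aldehyde
Product: 11 diol (1S,10S,11S,12R,14S,15R): cyclohexane with CH2OH (C2) on C1 and the dioxolanyl group (C9) on C10 and OH on C11 and CH3 on C12 and the CH(CH3)CH2OTBS chain on C14, via organoborane 10 (not isolated)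
Conditions: BH3·THF (2.5 equiv), THF, 0 °C → rt; then NaOH, H2O2, 0 °C
Reagents that add atoms: hydrogen peroxide, OO
Why: Hydroboration–oxidation places boron on the less substituted C11 and delivers H to C12 syn from the lower face, anti to the pseudo-axial C10 acetal, which sets the C12 methyl on the upper face (12R) and C11–OH on the lower face; the aldehyde is reduced to CH2OH in the same operation.

**Step 7**
Reactants: 11 diol
Product: 12 keto aldehyde (1S,10R,12R,14S,15R): as 11 but with C2 as CHO and C11 as ketone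
Conditions: Dess–Martin periodinane (2.6 equiv), NaHCO3, CH2Cl2, 0 °C → rt; used at once
Reagents that add atoms: none
Why: Dess–Martin oxidation of both alcohols under buffered, non-enolising conditions keeps the α-stereocentres C1, C10 and C12.

**Step 8**
Reactants: 13 2,3-dibromopropene; 14 allylmagnesium bromide
Product: 15 2-bromohexa-1,5-diene
Conditions: Et2O, 0 °C → rt
Reagents that add atoms: none
Why: Grignard allylation of the allylic C–Br bond (SN2 or SN2′ give the same product) leaves the unreactive vinylic bromide in place.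

**Step 9**
Reactants: 12 keto aldehyde; 15 2-bromohexa-1,5-diene
Product: 17 allylic alcohol (1S,2S,10R,12R,14S,15R): 12 with C2 as CH(OH) bearing the hexa-1,5-dien-2-yl group (C3=C18 and C4–C6), via alkenylchromium reagent 16 (not isolated)
Conditions: 15 (2 equiv), CrCl2 (4 equiv), NiCl2 (2 mol %), Kishi oxazoline–sulfonamide ligand (4.4 equiv, enantiomer for Re-face transfer), Et3N, THF, rt
Reagents that add atoms: none
Why: Asymmetric Nozaki–Hiyama–Kishi coupling, in which zerovalent nickel inserts into the C–Br bond and hands the alkenyl group to chromium, which adds only to the aldehyde (ketone, acetal and silyl ether are inert); the chiral sulfonamide on chromium directs addition to the Re face of C2 to give the 2S carbinol under reagent control.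

**Step 10**
Reactants: 17 allylic alcohol; 18 methallyltrimethylsilane
Product: 21 tetrahydrofuran ketone (1S,2S,9S,10R,12R,14S,15R): cis-fused 2,9-epoxy bicycle with methallyl on C9 and the hexadienyl group on C2, via mixed acetal 19 (not isolated), via oxocarbenium ion 20 (not isolated)
Conditions: 18 (3 equiv), TMSOTf (0.3 equiv), CH2Cl2, −78 → −40 °C
Reagents that add atoms: none
Why: Acid-mediated transacetalisation lets the C2 hydroxyl close the tetrahydrofuran (O–C9 bond), re-ionisation gives the cis-fused bicyclic oxocarbenium ion, and Hosomi–Sakurai attack of the allylsilane on its convex face, anti to the C10–C11 bond, sets C9 (S) with C8 cis to C3.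

**Step 11**
Reactants: 21 tetrahydrofuran ketone
Product: 22 C11 alcohol (1S,2S,9S,10S,11R,12R,14S,15R)
Conditions: LiBH(s-Bu)3, THF, −78 °C; aqueous NH4Cl
Reagents that add atoms: none
Why: The bulky hydride (L-Selectride reduction) attacks the ketone from the lower face because the upper face is blocked by the C9, C2 and C12-methyl groups, giving the 11R alcohol cis to both neighbours; at −78 °C the labile C10 and C12 centres do not enolise.

**Step 12**
Reactants: 22 C11 alcohol
Product: 23 butanoate diene (C11 O-butanoyl derivative of 22)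
Conditions: (PrCO)2O, Et3N, DMAP, CH2Cl2, rt
Reagents that add atoms: butyric anhydride, CCCC(=O)OC(=O)CCC
Why: DMAP-catalysed acylation of the only free hydroxyl installs the butanoate with retention.

**Step 13**
Reactants: 23 butanoate diene
Product: 24 tricyclic oxonene: 2,9-epoxy bridged 9-membered ring with (Z)-C6=C7 and exocyclic C3=C18 methylene and C16–OTBS
Conditions: second-generation Grubbs catalyst RuCl2(=CHPh)(H2IMes)(PCy3) (10 mol %), toluene, 80 °C, 1 mM
Reagents that add atoms: none
Why: Ring-closing metathesis starts at the monosubstituted C6 vinyl group and closes onto the cis-disposed methallyl group; the ring enforces the (Z)-trisubstituted alkene, and the hindered C3=C18 alkene cannot give a reasonable ring.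

**Step 14**
Reactants: 24 tricyclic oxonene
Product: 26 4-deoxyasbestinin C, via silyloxonium ion 25 (not isolated)
Conditions: [N,N′-bis(3,5-di-tert-butylsalicylidene)ethylenediaminato]cobalt (5 mol %), N-fluoro-2,4,6-trimethylpyridinium tetrafluoroborate (1.5 equiv), PhSiH3 (1.5 equiv), PhCF3, 0 °C → rt
Reagents that add atoms: none
Why: Proposed new method: the divalent cobalt salen complex is oxidised by the N-fluoropyridinium salt and converted by the silane into a trivalent cobalt hydride that transfers a hydrogen atom to the unhindered C18 terminus of the 1,1-disubstituted alkene (the endocyclic trisubstituted C6=C7 alkene reacts much more slowly), the tertiary C3 radical is captured and oxidised to an alkylcobalt/carbocation, the tethered silyl ether oxygen O16 closes the seven-membered ring from the C1 side in the rotamer with C2–H eclipsing the methylene (least allylic strain) to give 3S, and fluoride removes the silyl group from oxonium ion 25; the closest known reaction type is the cobalt-salen/N-fluoropyridinium/silane Mukaiyama-type hydroalkoxylation (hydrogen atom transfer, radical–polar crossover) of unactivated alkenes, known for five- and six-membered ethers but not for a bridging oxepane with a fully substituted ether stereocentre beside a second alkene.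

**Compound list**
1 | methyl (S)-3-hydroxy-2-methylpropanoate | OC[C@H](C)C(=O)OC | starting material
2 | methyl (S)-3-[(tert-butyldimethylsilyl)oxy]-2-methylpropanoate | CC(C)(C)[Si](C)(C)OC[C@H](C)C(=O)OC | intermediate
3 | (S)-3-[(tert-butyldimethylsilyl)oxy]-2-methylpropanal | CC(C)(C)[Si](C)(C)OC[C@H](C)C=O | intermediate
4 | (R,E)-5-[(tert-butyldimethylsilyl)oxy]-4-methylpent-2-enal | CC(C)(C)[Si](C)(C)OC[C@H](C)/C=C/C=O | intermediate
5 | methacrolein | CC(=C)C=O | starting material
6 | (1,3-dioxolan-2-ylmethyl)triphenylphosphonium bromide | [Br-].O1CCOC1C[P+](c1ccccc1)(c1ccccc1)c1ccccc1 | starting material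
7 | (1,3-dioxolan-2-ylmethylidene)triphenylphosphorane | O1CCOC1C=P(c1ccccc1)(c1ccccc1)c1ccccc1 | intermediate (not isolated)
8 | (E)-2-(3-methylbuta-1,3-dien-1-yl)-1,3-dioxolane | C=C(C)/C=C/C1OCCO1 | intermediate
9 | (1S,2R,6S)-6-[(R)-1-(TBSO)propan-2-yl]-2-(1,3-dioxolan-2-yl)-4-methylcyclohex-3-ene-1-carbaldehyde | CC(C)(C)[Si](C)(C)OC[C@H](C)[C@@H]1CC(C)=C[C@@H](C2OCCO2)[C@H]1C=O | intermediate
10 | organoborane from 9 (C11–BH2 and C2–O–BH2, idealised monomer) | CC(C)(C)[Si](C)(C)OC[C@H](C)[C@@H]1C[C@@H](C)[C@H](B)[C@@H](C2OCCO2)[C@H]1COB | intermediate (not isolated)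
11 | diol (1S,10S,11S,12R,14S,15R) | CC(C)(C)[Si](C)(C)OC[C@H](C)[C@@H]1C[C@@H](C)[C@H](O)[C@@H](C2OCCO2)[C@H]1CO | intermediate
12 | keto aldehyde (1S,10R,12R,14S,15R) | CC(C)(C)[Si](C)(C)OC[C@H](C)[C@@H]1C[C@@H](C)C(=O)[C@@H](C2OCCO2)[C@H]1C=O | intermediate
13 | 2,3-dibromopropene | BrCC(Br)=C | starting material
14 | allylmagnesium bromide | C=CC[Mg]Br | starting material
15 | 2-bromohexa-1,5-diene | C=C(Br)CCC=C | intermediate
16 | dichloro(hexa-1,5-dien-2-yl)chromium (trivalent chromium, chiral ligand omitted) | C=C(CCC=C)[Cr](Cl)Cl | intermediate (not isolated)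
17 | allylic alcohol (1S,2S,10R,12R,14S,15R) | CC(C)(C)[Si](C)(C)OC[C@H](C)[C@@H]1C[C@@H](C)C(=O)[C@@H](C2OCCO2)[C@H]1[C@H](O)C(=C)CCC=C | intermediate
18 | methallyltrimethylsilane | CC(=C)C[Si](C)(C)C | starting material
19 | mixed acetal: C9 (2-hydroxyethoxy) tetrahydrofuran | CC(C)(C)[Si](C)(C)OC[C@H](C)[C@@H]1C[C@@H](C)C(=O)[C@@H]2[C@H]1[C@@H](C(=C)CCC=C)OC2OCCO | intermediate (not isolated)
20 | bicyclic oxocarbenium ion (C9=O+) | CC(C)(C)[Si](C)(C)OC[C@H](C)[C@@H]1C[C@@H](C)C(=O)[C@@H]2[C@H]1[C@@H](C(=C)CCC=C)[O+]=C2 | intermediate (not isolated)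
21 | tetrahydrofuran ketone (1S,2S,9S,10R,12R,14S,15R) | CC(C)(C)[Si](C)(C)OC[C@H](C)[C@@H]1C[C@@H](C)C(=O)[C@@H]2[C@H]1[C@@H](C(=C)CCC=C)O[C@H]2CC(C)=C | intermediate
22 | C11 alcohol (1S,2S,9S,10S,11R,12R,14S,15R) | CC(C)(C)[Si](C)(C)OC[C@H](C)[C@@H]1C[C@@H](C)[C@@H](O)[C@@H]2[C@H]1[C@@H](C(=C)CCC=C)O[C@H]2CC(C)=C | intermediate
23 | butanoate diene | CC(C)(C)[Si](C)(C)OC[C@H](C)[C@@H]1C[C@@H](C)[C@@H](OC(=O)CCC)[C@@H]2[C@H]1[C@@H](C(=C)CCC=C)O[C@H]2CC(C)=C | intermediate
24 | tricyclic oxonene, (Z)-C6=C7, exocyclic C3=C18, C16–OTBS | CC(C)(C)[Si](C)(C)OC[C@H](C)[C@@H]1C[C@@H](C)[C@@H](OC(=O)CCC)[C@@H]2[C@H]1[C@@H](C(=C)CC/C=C(/C)C3)O[C@H]23 | intermediate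
25 | O16-silyloxonium ion of the closed oxepane | CCCC(=O)O[C@H]1[C@@H]2[C@@H]3[C@@H](C[C@H]1C)[C@@H](C)C[O+]([Si](C)(C)C(C)(C)C)[C@@]1(C)CC/C=C(/C)C[C@@H]2O[C@@H]31 | intermediate (not isolated)
26 | 4-deoxyasbestinin C (1S,2S,3S,9S,10R,11R,12R,14S,15R; 6Z) | CCCC(=O)O[C@H]1[C@@H]2[C@@H]3[C@@H](C[C@H]1C)[C@@H](C)CO[C@@]1(C)CC/C=C(/C)C[C@@H]2O[C@@H]31 | target

**Step count and risks**
Total steps: 14. Longest linear sequence: 12 (steps 1–3, 5–7, 9–14).

Most likely to fail, first: step 14 (the proposed new ring closure). Risks are hydrogen atom transfer to the C6=C7 alkene, elimination of the C3 cation, and the wrong C3 epimer. The fallback uses known chemistry, sets out from 24 and returns at 26. HF·pyridine in THF removes the silyl group to give the primary alcohol F6. N-iodosuccinimide in CH2Cl2 at 0 °C then effects a 7-exo iodoetherification (O16 onto C3, iodine on C18) to give the iodomethyl oxepane F7. Bu3SnH with AIBN and catalytic PhSeSePh in benzene at 80 °C (fast hydrogen transfer to outrun transannular radical cyclisation) reduces C18–I to the methyl group of 26. The facial argument at C3 is the same as in step 14, so this fallback does not remove the C3 risk.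

Second: step 5 (slow reaction of the β-branched enal, loss of the dienyl acetal in aqueous acid, possible scrambling of C15 through a dienamine). The fallback sets out from 3 and returns at 11. Masamune–Roush olefination of 3 with (R)-4-benzyl-3-[(diethoxyphosphoryl)acetyl]oxazolidin-2-one (LiCl, iPr2NEt, MeCN) gives the N-enoyl oxazolidinone F1. An auxiliary-controlled Diels–Alder reaction with 8 (Me2AlCl, CH2Cl2, −78 °C; diene anti to benzyl on the chelated s-cis imide, endo) gives the imide adduct F2. LiBH4 (THF/MeOH, 0 °C) cleaves the auxiliary to the primary alcohol F3, and the hydroboration–oxidation conditions of step 6 convert F3 into 11.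

Third: step 9 (the intrinsic Felkin bias of the aldehyde may oppose the ligand at C2). The fallback sets out from 12 and returns at 17. Addition of hexa-1,5-dien-2-ylcerium dichloride (from 15, t-BuLi, CeCl3, THF, −78 °C) gives the C2-epimeric allylic alcohols F4. Dess–Martin oxidation gives the enone F5. Reduction with 2-methyl-CBS-oxazaborolidine (enantiomer chosen for the 2S carbinol) and catecholborane at −78 °C sets C2 at the ketone stage (the enone carbonyl reacts before the doubly α-branched C11 ketone), giving 17.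

**Further compounds**
F1 | step 5 | (R)-4-benzyl-3-[(R,E)-5-(tert-butyldimethylsilyloxy)-4-methylpent-2-enoyl]oxazolidin-2-one | CC(C)(C)[Si](C)(C)OC[C@H](C)/C=C/C(=O)N1[C@H](Cc2ccccc2)COC1=O
F2 | step 5 | Diels–Alder adduct imide (ring stereocentres as in 9) | CC(C)(C)[Si](C)(C)OC[C@H](C)[C@@H]1CC(C)=C[C@@H](C2OCCO2)[C@H]1C(=O)N1[C@H](Cc2ccccc2)COC1=O
F3 | step 5 | primary alcohol (9 with CH2OH in place of CHO) | CC(C)(C)[Si](C)(C)OC[C@H](C)[C@@H]1CC(C)=C[C@@H](C2OCCO2)[C@H]1CO
F4 | step 9 | C2-epimeric mixture of allylic alcohol 17 | CC(C)(C)[Si](C)(C)OC[C@H](C)[C@@H]1C[C@@H](C)C(=O)[C@@H](C2OCCO2)[C@H]1C(O)C(=C)CCC=C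
F5 | step 9 | C2 enone | CC(C)(C)[Si](C)(C)OC[C@H](C)[C@@H]1C[C@@H](C)C(=O)[C@@H](C2OCCO2)[C@H]1C(=O)C(=C)CCC=C
F6 | step 14 | primary alcohol (24 without the silyl group) | OC[C@H](C)[C@@H]1C[C@@H](C)[C@@H](OC(=O)CCC)[C@@H]2[C@H]1[C@@H](C(=C)CC/C=C(/C)C3)O[C@H]23
F7 | step 14 | 18-iodo-4-deoxyasbestinin C (iodomethyl oxepane) | CCCC(=O)O[C@H]1[C@@H]2[C@@H]3[C@@H](C[C@H]1C)[C@@H](C)CO[C@@]1(CI)CC/C=C(/C)C[C@@H]2O[C@@H]31
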